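Ring C (C1 carries the oxygen to ring B, C3 and C4 carry hydroxyls, C5 carries the oxygen to ring D, C2 and C6 carry hydrogen) is a 1,3,5-trioxygenated benzene with one extra oxygen at C4; a vinylketene and an alkynyl ether assemble exactly this pattern.
The target comes from a dodecabenzyl ring C phenol by one global hydrogenolysis.
Ring C is disconnected at C2–C3 and C1–C6 ([2+2]) and at C3–C4 (6π closure) into a cyclobutenone carrying rings D and E plus the C4 benzyloxy group, and an aryloxyacetylene carrying rings A and B; ring C is the only ring made and it is made last.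
The cyclobutenone comes from the DE aryloxyacetylene and benzyloxyketene; both aryloxyacetylenes come from the DE and AB phenols through E-dichlorovinyl ethers (trichloroethylene, then n-BuLi).
Each phenol comes from an Ullmann coupling of a benzylated phenol with an ortho-bromobenzaldehyde followed by Baeyer–Villiger oxidation; rings A, B, D and E are bought as two trihydroxybenzaldehydes and 5-bromoresorcinol.

Key step: step 17

Remark: the target has no stereocentre; the cyclobutenone and the sp3-containing annulation intermediates are racemic and lose their stereocentres on aromatisation; both aryloxyacetylenes are used directly after preparation.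

Step 1
Reactants: 1 3,4,5-trihydroxybenzaldehyde
Product: 2 3,4,5-tris(benzyloxy)benzaldehyde
Conditions: BnBr (3.5 equiv), K2CO3, DMF, 60 °C, argon
Reagents that add atoms: benzyl bromide BrCc1ccccc1
Why: Williamson etherification of the three phenoxides with benzyl bromide; the non-enolisable aldehyde is untouched by K2CO3.

Step 2
Reactants: 2 3,4,5-tris(benzyloxy)benzaldehyde
Product: 4 3,4,5-tris(benzyloxy)phenol, via aryl formate 3 (not isolated)
Conditions: mCPBA, CH2Cl2, 0 °C → rt; aq NaHCO3 wash; then K2CO3 (cat.), MeOH, rt, argon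
Reagents that add atoms: mCPBA OOC(=O)c1cccc(Cl)c1
Why: Baeyer–Villiger oxidation in which the electron-rich aryl group migrates to give formate 3, which base-catalysed methanolysis cleaves to the phenol.

Step 3
Reactants: 2 3,4,5-tris(benzyloxy)benzaldehyde
Product: 5 2-bromo-3,4,5-tris(benzyloxy)benzaldehyde
Conditions: NBS (1.05 equiv), MeCN, rt → 40 °C, dark
Reagents that add atoms: N-bromosuccinimide O=C1CCC(=O)N1Br
Why: Electrophilic aromatic bromination at one of the two equivalent free positions of the trialkoxy ring, which is far more electron-rich than the benzyl phenyl rings.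

Step 4
Reactants: 4 3,4,5-tris(benzyloxy)phenol; 5 2-bromo-3,4,5-tris(benzyloxy)benzaldehyde
Product: 6 3,4,5-tris(benzyloxy)-2-[3,4,5-tris(benzyloxy)phenoxy]benzaldehyde
Conditions: CuI (10 mol %), picolinic acid (20 mol %), K3PO4, DMSO, 90 °C, argon
Reagents that add atoms: none
Why: Ullmann diaryl ether coupling in which the unhindered, electron-rich phenoxide of 4 replaces the bromide of 5, whose ortho formyl group accelerates the copper-mediated substitution.

Step 5
Reactants: 6 3,4,5-tris(benzyloxy)-2-[3,4,5-tris(benzyloxy)phenoxy]benzaldehyde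
Product: 8 3,4,5-tris(benzyloxy)-2-[3,4,5-tris(benzyloxy)phenoxy]phenol (DE phenol; its aryloxy group is called DE-aryloxy below), via DE formate 7 (not isolated)
Conditions: mCPBA, CH2Cl2, 0 °C → rt; aq NaHCO3 wash; then K2CO3 (cat.), MeOH, rt, argon
Reagents that add atoms: mCPBA OOC(=O)c1cccc(Cl)c1
Why: Baeyer–Villiger oxidation; the aryl group, with aryloxy ortho and benzyloxy para to the formyl group, migrates in preference to hydrogen, and formate 7 is methanolysed to the ring D phenol.

Step 6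
Reactants: 8 DE phenol; 9 trichloroethylene
Product: 10 (E)-1,2-dichlorovinyl ether of the DE phenol
Conditions: K2CO3, DMF, 70 °C
Reagents that add atoms: none
Why: The phenoxide adds anti to dichloroacetylene formed in the flask from trichloroethylene and base, which gives the E-1,2-dichlorovinyl aryl ether (known preparation of such ethers from phenols).

Step 7
Reactants: 10 (E)-1,2-dichlorovinyl ether of the DE phenol
Product: 12 DE aryloxyacetylene (ethynyl ether of 8), via lithium acetylide 11 (not isolated)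
Conditions: n-BuLi (2.2 equiv), THF, −78 → −40 °C; then MeOH, −78 °C
Reagents that add atoms: none
Why: n-BuLi removes the vinyl proton, loss of LiCl gives the chloroalkynyl ether and lithium–chlorine exchange gives acetylide 11, which methanol protonates (dichlorovinyl ether route to alkynyl ethers); at −78 °C the benzyl ethers are not metallated.

Step 8
Reactants: 12 DE aryloxyacetylene; 13 benzyloxyacetyl chloride
Product: 15 racemic 4-(benzyloxy)-3-(DE-aryloxy)cyclobut-2-en-1-one, via benzyloxyketene 14 (not isolated)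
Conditions: Et3N, toluene, 0 °C → rt, slow addition of 13 (2 equiv)
Reagents that add atoms: none
Why: Et3N dehydrochlorinates 13 to benzyloxyketene 14, which adds to the alkynyl ether in a polarised [2+2] cycloaddition (alkyne CH carbon to ketene carbonyl carbon), so the aryloxy group sits at C3 and the benzyloxy group at C4; the C4 stereocentre forms racemic and is erased in step 17.

Step 9
Reactants: 16 2,4,6-trihydroxybenzaldehyde
Product: 17 2,4,6-tris(benzyloxy)benzaldehyde
Conditions: BnBr (3.6 equiv), K2CO3, DMF, 70 °C, argon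
Reagents that add atoms: benzyl bromide BrCc1ccccc1
Why: Williamson etherification; the formyl group lowers the nucleophilicity of the ring carbons so that O-alkylation should dominate, and heating brings the two hydrogen-bonded ortho hydroxyls to reaction.

Step 10
Reactants: 17 2,4,6-tris(benzyloxy)benzaldehyde
Product: 19 2,4,6-tris(benzyloxy)phenol, via aryl formate 18 (not isolated)
Conditions: mCPBA (1.1 equiv), CH2Cl2, 0 °C; aq NaHCO3 wash; then K2CO3 (cat.), MeOH, rt, argon
Reagents that add atoms: mCPBA OOC(=O)c1cccc(Cl)c1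
Why: Baeyer–Villiger oxidation of a 2,4,6-trialkoxybenzaldehyde, where aryl migration is strongly favoured, followed by methanolysis of formate 18 under exclusion of air.

Step 11
Reactants: 20 5-bromoresorcinol
Product: 21 1,3-bis(benzyloxy)-5-bromobenzene
Conditions: BnBr (2.3 equiv), K2CO3, DMF, 50 °C
Reagents that add atoms: benzyl bromide BrCc1ccccc1
Why: Williamson etherification of both phenoxides; the aryl bromide is inert to these conditions.

Step 12
Reactants: 21 1,3-bis(benzyloxy)-5-bromobenzene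
Product: 23 2-bromo-4,6-bis(benzyloxy)benzaldehyde, via iminium salt 22 (not isolated)
Conditions: POCl3, DMF, 0 °C → 80 °C; then ice-water, rt
Reagents that add atoms: N,N-dimethylformamide CN(C)C=O; water O
Why: Vilsmeier–Haack formylation; the chloroiminium ion should attack the position ortho to bromine and para to one benzyloxy group in preference to the more crowded position between the two benzyloxy groups, and water hydrolyses iminium salt 22 to the aldehyde.

Step 13
Reactants: 19 2,4,6-tris(benzyloxy)phenol; 23 2-bromo-4,6-bis(benzyloxy)benzaldehyde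
Product: 24 2,4-bis(benzyloxy)-6-[2,4,6-tris(benzyloxy)phenoxy]benzaldehyde
Conditions: CuI (20 mol %), picolinic acid (40 mol %), K3PO4, DMSO, 100 °C, argon
Reagents that add atoms: none
Why: Ullmann diaryl ether coupling with the CuI–picolinic acid system, which is suited to ortho-substituted partners; the di-ortho-substituted phenoxide of 19 couples at the bromide activated by the ortho formyl group.

Step 14
Reactants: 24 2,4-bis(benzyloxy)-6-[2,4,6-tris(benzyloxy)phenoxy]benzaldehyde
Product: 26 2,4-bis(benzyloxy)-6-[2,4,6-tris(benzyloxy)phenoxy]phenol (AB phenol; its aryloxy group is called AB-aryloxy below), via AB formate 25 (not isolated)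
Conditions: mCPBA (1.1 equiv), CH2Cl2, 0 °C; aq NaHCO3 wash; then K2CO3 (cat.), MeOH, rt, argon
Reagents that add atoms: mCPBA OOC(=O)c1cccc(Cl)c1
Why: Baeyer–Villiger oxidation of a benzaldehyde with oxygen substituents at both ortho positions and the para position, so aryl migration is fast, followed by methanolysis of formate 25.

Step 15
Reactants: 26 AB phenol; 9 trichloroethylene
Product: 27 (E)-1,2-dichlorovinyl ether of the AB phenol
Conditions: K2CO3, DMF, 70 °C
Reagents that add atoms: none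
Why: Anti addition of the phenoxide to dichloroacetylene generated in the flask, as in step 6; the small, linear electrophile tolerates the two ortho substituents of the phenoxide.

Step 16
Reactants: 27 (E)-1,2-dichlorovinyl ether of the AB phenol
Product: 29 AB aryloxyacetylene (ethynyl ether of 26), via lithium acetylide 28 (not isolated)
Conditions: n-BuLi (2.2 equiv), THF, −78 → −40 °C; then MeOH, −78 °C
Reagents that add atoms: none
Why: Deprotonation, loss of LiCl and lithium–chlorine exchange give acetylide 28, which is protonated to the terminal alkynyl ether, as in step 7.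

Step 17
Reactants: 15 racemic 4-(benzyloxy)-3-(DE-aryloxy)cyclobut-2-en-1-one; 29 AB aryloxyacetylene (1.3 equiv)
Product: 34 2-(benzyloxy)-3-(DE-aryloxy)-5-(AB-aryloxy)phenol (dodecabenzyl pentamer with free ring C hydroxyl), via vinylketene 30 (not isolated), via vinylcyclobutenone 31 (not isolated), via dienylketene 32 (not isolated), via cyclohexadienone 33 (not isolated)
Conditions: toluene (0.1 M), 80 °C, then 110 °C, argon
Reagents that add atoms: none
Why: On heating, 15 opens by conrotatory 4π electrocyclic cleavage of its C(=O)–CH(OBn) bond (benzyloxy group turning outward) to vinylketene 30, whose carbonyl carbon is attacked by the nucleophilic CH carbon of ynol ether 29 in a polarised [2+2] addition that forms ring C bonds C2–C3 and C1–C6 and gives vinylcyclobutenone 31. A second, reversible 4π opening gives dienylketene 32, and the isomer with the ketene and the benzyloxyvinyl terminus cis on the central double bond closes the C3–C4 bond; tautomerisation of cyclohexadienone 33 then gives phenol 34. The closest known reaction is the Danheiser benzannulation of cyclobutenones with alkoxyacetylenes, which gives resorcinol monoethers. Ring C, the only ring closed, forms by thermal disrotatory 6π electrocyclisation of the dienylketene. No stereocentre is created in the product: the racemic centres of 15, 31 and 33 all become aromatic carbons. The step needs one regiochemical outcome, the ring B oxygen meta to the new hydroxyl, and the polarity of the ynol ether secures it, while the substituents of 15 fix the ring D oxygen at C5 and the benzyloxy group at C4; heat alone drives the cascade, so benzyl and diaryl ethers are untouched.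

Step 18
Reactants: 34 dodecabenzyl pentamer phenol
Product: 35 Pseudopentafuhalol D
Conditions: H2 (1 atm), Pd/C (10 % Pd), THF–MeOH, rt; filtration and evaporation under argon
Reagents that add atoms: none
Why: Hydrogenolysis of benzyl aryl ethers over palladium on carbon; the four diaryl ether bonds and the arene rings are inert under these conditions, and all twelve benzyl groups leave as toluene.

Compound list
1 | 3,4,5-trihydroxybenzaldehyde | O=Cc1cc(O)c(O)c(O)c1 | starting material
2 | 3,4,5-tris(benzyloxy)benzaldehyde | O=Cc1cc(OCc9ccccc9)c(OCc9ccccc9)c(OCc9ccccc9)c1 | intermediate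
3 | 3,4,5-tris(benzyloxy)phenyl formate | O=COc1cc(OCc9ccccc9)c(OCc9ccccc9)c(OCc9ccccc9)c1 | intermediate (not isolated)
4 | 3,4,5-tris(benzyloxy)phenol | Oc1cc(OCc9ccccc9)c(OCc9ccccc9)c(OCc9ccccc9)c1 | intermediate
5 | 2-bromo-3,4,5-tris(benzyloxy)benzaldehyde | O=Cc1cc(OCc9ccccc9)c(OCc9ccccc9)c(OCc9ccccc9)c1Br | intermediate
6 | 3,4,5-tris(benzyloxy)-2-[3,4,5-tris(benzyloxy)phenoxy]benzaldehyde | O=Cc1cc(OCc9ccccc9)c(OCc9ccccc9)c(OCc9ccccc9)c1Oc1cc(OCc9ccccc9)c(OCc9ccccc9)c(OCc9ccccc9)c1 | intermediate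
7 | 3,4,5-tris(benzyloxy)-2-[3,4,5-tris(benzyloxy)phenoxy]phenyl formate | O=COc1cc(OCc9ccccc9)c(OCc9ccccc9)c(OCc9ccccc9)c1Oc1cc(OCc9ccccc9)c(OCc9ccccc9)c(OCc9ccccc9)c1 | intermediate (not isolated)
8 | 3,4,5-tris(benzyloxy)-2-[3,4,5-tris(benzyloxy)phenoxy]phenol (DE phenol) | Oc1cc(OCc9ccccc9)c(OCc9ccccc9)c(OCc9ccccc9)c1Oc1cc(OCc9ccccc9)c(OCc9ccccc9)c(OCc9ccccc9)c1 | intermediate
9 | trichloroethylene | ClC=C(Cl)Cl | starting material
10 | (E)-1,2-dichlorovinyl ether of the DE phenol | Cl/C=C(/Cl)Oc1cc(OCc9ccccc9)c(OCc9ccccc9)c(OCc9ccccc9)c1Oc1cc(OCc9ccccc9)c(OCc9ccccc9)c(OCc9ccccc9)c1 | intermediate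
11 | lithium acetylide of the DE aryloxyacetylene | [Li]C#COc1cc(OCc9ccccc9)c(OCc9ccccc9)c(OCc9ccccc9)c1Oc1cc(OCc9ccccc9)c(OCc9ccccc9)c(OCc9ccccc9)c1 | intermediate (not isolated)
12 | DE aryloxyacetylene, 1-(ethynyloxy)-3,4,5-tris(benzyloxy)-2-[3,4,5-tris(benzyloxy)phenoxy]benzene | C#COc1cc(OCc9ccccc9)c(OCc9ccccc9)c(OCc9ccccc9)c1Oc1cc(OCc9ccccc9)c(OCc9ccccc9)c(OCc9ccccc9)c1 | intermediate
13 | benzyloxyacetyl chloride | O=C(Cl)COCc1ccccc1 | starting material
14 | benzyloxyketene | O=C=COCc1ccccc1 | intermediate (not isolated)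
15 | racemic 4-(benzyloxy)-3-(DE-aryloxy)cyclobut-2-en-1-one | O=C1C=C(Oc2cc(OCc9ccccc9)c(OCc9ccccc9)c(OCc9ccccc9)c2Oc2cc(OCc9ccccc9)c(OCc9ccccc9)c(OCc9ccccc9)c2)C1OCc9ccccc9 | intermediate
16 | 2,4,6-trihydroxybenzaldehyde | O=Cc1c(O)cc(O)cc1O | starting material
17 | 2,4,6-tris(benzyloxy)benzaldehyde | O=Cc1c(OCc9ccccc9)cc(OCc9ccccc9)cc1OCc9ccccc9 | intermediate
18 | 2,4,6-tris(benzyloxy)phenyl formate | O=COc1c(OCc9ccccc9)cc(OCc9ccccc9)cc1OCc9ccccc9 | intermediate (not isolated)
19 | 2,4,6-tris(benzyloxy)phenol | Oc1c(OCc9ccccc9)cc(OCc9ccccc9)cc1OCc9ccccc9 | intermediate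
20 | 5-bromoresorcinol | Oc1cc(O)cc(Br)c1 | starting material
21 | 1,3-bis(benzyloxy)-5-bromobenzene | Brc1cc(OCc9ccccc9)cc(OCc9ccccc9)c1 | intermediate
22 | N-[2-bromo-4,6-bis(benzyloxy)benzylidene]-N-methylmethanaminium salt (drawn as chloride) | C[N+](C)=Cc1c(Br)cc(OCc9ccccc9)cc1OCc9ccccc9.[Cl-] | intermediate (not isolated)
23 | 2-bromo-4,6-bis(benzyloxy)benzaldehyde | O=Cc1c(Br)cc(OCc9ccccc9)cc1OCc9ccccc9 | intermediate
24 | 2,4-bis(benzyloxy)-6-[2,4,6-tris(benzyloxy)phenoxy]benzaldehyde | O=Cc1c(OCc9ccccc9)cc(OCc9ccccc9)cc1Oc1c(OCc9ccccc9)cc(OCc9ccccc9)cc1OCc9ccccc9 | intermediate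
25 | 2,4-bis(benzyloxy)-6-[2,4,6-tris(benzyloxy)phenoxy]phenyl formate | O=COc1c(OCc9ccccc9)cc(OCc9ccccc9)cc1Oc1c(OCc9ccccc9)cc(OCc9ccccc9)cc1OCc9ccccc9 | intermediate (not isolated)
26 | 2,4-bis(benzyloxy)-6-[2,4,6-tris(benzyloxy)phenoxy]phenol (AB phenol) | Oc1c(OCc9ccccc9)cc(OCc9ccccc9)cc1Oc1c(OCc9ccccc9)cc(OCc9ccccc9)cc1OCc9ccccc9 | intermediate
27 | (E)-1,2-dichlorovinyl ether of the AB phenol | Cl/C=C(/Cl)Oc1c(OCc9ccccc9)cc(OCc9ccccc9)cc1Oc1c(OCc9ccccc9)cc(OCc9ccccc9)cc1OCc9ccccc9 | intermediate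
28 | lithium acetylide of the AB aryloxyacetylene | [Li]C#COc1c(OCc9ccccc9)cc(OCc9ccccc9)cc1Oc1c(OCc9ccccc9)cc(OCc9ccccc9)cc1OCc9ccccc9 | intermediate (not isolated)
29 | AB aryloxyacetylene, 2-(ethynyloxy)-1,5-bis(benzyloxy)-3-[2,4,6-tris(benzyloxy)phenoxy]benzene | C#COc1c(OCc9ccccc9)cc(OCc9ccccc9)cc1Oc1c(OCc9ccccc9)cc(OCc9ccccc9)cc1OCc9ccccc9 | intermediate
30 | vinylketene, 4-(benzyloxy)-3-(DE-aryloxy)buta-1,3-dien-1-one, benzyloxy group trans to the ketene carbon | O=C=C/C(Oc1cc(OCc9ccccc9)c(OCc9ccccc9)c(OCc9ccccc9)c1Oc1cc(OCc9ccccc9)c(OCc9ccccc9)c(OCc9ccccc9)c1)=C/OCc9ccccc9 | intermediate (not isolated)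
31 | racemic 3-(AB-aryloxy)-4-[2-(benzyloxy)-1-(DE-aryloxy)vinyl]cyclobut-2-en-1-one | O=C1C=C(Oc2c(OCc9ccccc9)cc(OCc9ccccc9)cc2Oc2c(OCc9ccccc9)cc(OCc9ccccc9)cc2OCc9ccccc9)C1/C(Oc2cc(OCc9ccccc9)c(OCc9ccccc9)c(OCc9ccccc9)c2Oc2cc(OCc9ccccc9)c(OCc9ccccc9)c(OCc9ccccc9)c2)=C/OCc9ccccc9 | intermediate (not isolated)
32 | dienylketene, 3-(AB-aryloxy)-5-(DE-aryloxy)-6-(benzyloxy)hexa-1,3,5-trien-1-one, ketene carbon and C5 cis on the central double bond | C(/C=C=O)(Oc1c(OCc9ccccc9)cc(OCc9ccccc9)cc1Oc1c(OCc9ccccc9)cc(OCc9ccccc9)cc1OCc9ccccc9)=C/C(Oc1cc(OCc9ccccc9)c(OCc9ccccc9)c(OCc9ccccc9)c1Oc1cc(OCc9ccccc9)c(OCc9ccccc9)c(OCc9ccccc9)c1)=C/OCc9ccccc9 | intermediate (not isolated)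
33 | racemic 6-(benzyloxy)-3-(AB-aryloxy)-5-(DE-aryloxy)cyclohexa-2,4-dien-1-one | O=C1C=C(Oc2c(OCc9ccccc9)cc(OCc9ccccc9)cc2Oc2c(OCc9ccccc9)cc(OCc9ccccc9)cc2OCc9ccccc9)C=C(Oc2cc(OCc9ccccc9)c(OCc9ccccc9)c(OCc9ccccc9)c2Oc2cc(OCc9ccccc9)c(OCc9ccccc9)c(OCc9ccccc9)c2)C1OCc9ccccc9 | intermediate (not isolated)
34 | 2-(benzyloxy)-3-(DE-aryloxy)-5-(AB-aryloxy)phenol (dodecabenzyl pentamer) | Oc1cc(Oc2c(OCc9ccccc9)cc(OCc9ccccc9)cc2Oc2c(OCc9ccccc9)cc(OCc9ccccc9)cc2OCc9ccccc9)cc(Oc2cc(OCc9ccccc9)c(OCc9ccccc9)c(OCc9ccccc9)c2Oc2cc(OCc9ccccc9)c(OCc9ccccc9)c(OCc9ccccc9)c2)c1OCc9ccccc9 | intermediate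
35 | Pseudopentafuhalol D | Oc1cc(O)c(Oc2cc(O)cc(O)c2Oc2cc(O)c(O)c(Oc3cc(O)c(O)c(O)c3Oc3cc(O)c(O)c(O)c3)c2)c(O)c1 | target

Total step count: 18.
Longest linear sequence: 9 steps (steps 1, 2, 4, 5, 6, 7, 8, 17, 18).

Steps most likely to fail

Step 17. The vinylketene may be consumed by dimerisation, or by acylating the phenol already formed, faster than the hindered and only moderately nucleophilic aryloxyacetylene traps it. The terminal ynol ether may also oligomerise on heating. Any ester formed by acylation of 34 would be cleaved with K2CO3 in MeOH. The fallback gives up the annulation and builds ring C from a preformed arene by two Ullmann couplings; it sets out from phenols 26 and 8 and comes back to the route at target 35. Dakin oxidation (H2O2, NaOH) of commercial 3,5-dibromosalicylaldehyde gives 3,5-dibromobenzene-1,2-diol F1, and benzylation (BnBr, K2CO3, DMF) gives 1,2-bis(benzyloxy)-3,5-dibromobenzene F2. A first coupling with 26 (CuI, picolinic acid, K3PO4, DMSO, 100 °C) should take place at the bromide flanked by two hydrogens and give the ring C bromide F3; any regioisomer would be removed by chromatography. A second coupling under the same conditions with 8 at the remaining bromide, ortho to benzyloxy, gives the tridecabenzyl pentamer F4. Hydrogenolysis (H2, Pd/C, THF–MeOH) then gives 35.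

Step 8. Oligomerisation of benzyloxyketene may outrun its cycloaddition to the aryloxyacetylene, and premature ring opening of the cyclobutenone may consume unreacted alkyne. The fallback makes the same vinylketene 30 by photochemical Wolff rearrangement of a diazoketone, so the cyclobutenone is bypassed; it sets out from phenol 8 and comes back to the route at 34. Alkylation of 8 with methyl bromoacetate (K2CO3, acetone) gives methyl 2-(DE-aryloxy)acetate F5. Claisen formylation (NaH, HCO2Me, THF) and O-benzylation of the resulting enolate (BnBr, DMF) give methyl (Z)-3-(benzyloxy)-2-(DE-aryloxy)prop-2-enoate F6. Saponification (LiOH, THF–H2O) gives (Z)-3-(benzyloxy)-2-(DE-aryloxy)prop-2-enoic acid F7. Activation as the mixed anhydride (isobutyl chloroformate, N-methylmorpholine, THF, −15 °C) and treatment with CH2N2 give (Z)-4-(benzyloxy)-1-diazo-3-(DE-aryloxy)but-3-en-2-one F8. Irradiation of F8 through Pyrex at rt in the presence of 29 gives 30, which enters the cascade of step 17 (finished at 80 °C) to give 34.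

Step 13. Carbon–oxygen bond formation at copper between a di-ortho-substituted phenoxide and an ortho-substituted bromide may be slow, so that oxidation of the electron-rich phenol and reductive loss of bromine compete. The fallback replaces copper catalysis by nucleophilic aromatic substitution on a fluoroaldehyde; it sets out from phenol 19 and comes back to the route at 24. Commercial 1,3,5-trifluorobenzene with benzyl alcohol and NaH (2 equiv, NMP, 100 °C) gives 1,3-bis(benzyloxy)-5-fluorobenzene F9. Vilsmeier–Haack formylation (POCl3, DMF; then water) gives 2,4-bis(benzyloxy)-6-fluorobenzaldehyde F10. Addition–elimination with 19 (Cs2CO3, DMAc, 120 °C, argon) at the fluoride ortho to the formyl group gives 24.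

Further compounds
F1 | step 17 | 3,5-dibromobenzene-1,2-diol | Oc1c(O)cc(Br)cc1Br
F2 | step 17 | 1,2-bis(benzyloxy)-3,5-dibromobenzene | Brc1cc(Br)c(OCc9ccccc9)c(OCc9ccccc9)c1
F3 | step 17 | 1,2-bis(benzyloxy)-3-bromo-5-(AB-aryloxy)benzene | Brc1cc(Oc2c(OCc9ccccc9)cc(OCc9ccccc9)cc2Oc2c(OCc9ccccc9)cc(OCc9ccccc9)cc2OCc9ccccc9)cc(OCc9ccccc9)c1OCc9ccccc9
F4 | step 17 | 1,2-bis(benzyloxy)-3-(DE-aryloxy)-5-(AB-aryloxy)benzene (tridecabenzyl pentamer) | O(Cc9ccccc9)c1cc(Oc2c(OCc9ccccc9)cc(OCc9ccccc9)cc2Oc2c(OCc9ccccc9)cc(OCc9ccccc9)cc2OCc9ccccc9)cc(Oc2cc(OCc9ccccc9)c(OCc9ccccc9)c(OCc9ccccc9)c2Oc2cc(OCc9ccccc9)c(OCc9ccccc9)c(OCc9ccccc9)c2)c1OCc9ccccc9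
F5 | step 8 | methyl 2-(DE-aryloxy)acetate | COC(=O)COc1cc(OCc9ccccc9)c(OCc9ccccc9)c(OCc9ccccc9)c1Oc1cc(OCc9ccccc9)c(OCc9ccccc9)c(OCc9ccccc9)c1
F6 | step 8 | methyl (Z)-3-(benzyloxy)-2-(DE-aryloxy)prop-2-enoate | COC(=O)/C(Oc1cc(OCc9ccccc9)c(OCc9ccccc9)c(OCc9ccccc9)c1Oc1cc(OCc9ccccc9)c(OCc9ccccc9)c(OCc9ccccc9)c1)=C/OCc9ccccc9
F7 | step 8 | (Z)-3-(benzyloxy)-2-(DE-aryloxy)prop-2-enoic acid | OC(=O)/C(Oc1cc(OCc9ccccc9)c(OCc9ccccc9)c(OCc9ccccc9)c1Oc1cc(OCc9ccccc9)c(OCc9ccccc9)c(OCc9ccccc9)c1)=C/OCc9ccccc9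
F8 | step 8 | (Z)-4-(benzyloxy)-1-diazo-3-(DE-aryloxy)but-3-en-2-one | [N-]=[N+]=CC(=O)/C(Oc1cc(OCc9ccccc9)c(OCc9ccccc9)c(OCc9ccccc9)c1Oc1cc(OCc9ccccc9)c(OCc9ccccc9)c(OCc9ccccc9)c1)=C/OCc9ccccc9
F9 | step 13 | 1,3-bis(benzyloxy)-5-fluorobenzene | Fc1cc(OCc9ccccc9)cc(OCc9ccccc9)c1
F10 | step 13 | 2,4-bis(benzyloxy)-6-fluorobenzaldehyde | O=Cc1c(F)cc(OCc9ccccc9)cc1OCc9ccccc9
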